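## Retrosynthetic overview

1. Target 17 comes from its C1 silyl ether 16. In 16 the C11–C12 bond is cut to give alkenyl pinacol boronate 9 (C1–C11) and hindered benzoate 12 of 4-methyl-3-methylidenepentan-1-ol (C12–C16). The two are joined by lithiation–borylation–oxidation, a 1,2-metallate shift across a temporary C11–B–C12 bridge.
2. Enabling feature: C12 is an sp3 carbinol carbon bonded directly to sp2 C11. O12, as the benzoate, first directs the C12–H lithiation and then leaves, and it is put back by C–B oxidation, while C11 migrates readily from boron. Both oxiranes (C2–C3–O and C6–C7–O) are trisubstituted, carry no acidic H, and stay out of the reaction.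
3. 9 comes from cross metathesis of terminal alkene 8. 8 comes from Shi epoxidation of 6Z-diene 7, 7 from Negishi coupling of (Z)-iodide 6, and 6 from Stork–Zhao-type olefination of aldehyde 5. 5 comes from geraniol by Sharpless epoxidation, silylation and ozonolysis.
4. 12 comes from 3-bromobut-3-en-1-ol by Mitsunobu esterification and Negishi isopropylation.
5. Ring order: the C2–C3 oxirane is formed first (step 1) and the C6–C7 oxirane second (step 6). The key step neither makes nor breaks a ring.

Key step: step 10

Remark: atoms are numbered along the C16 chain from the CH2OH carbon (C1) to an isopropyl methyl (C16). In the required isomer C5 and C8 are cis on the C6–C7 oxirane (6R,7S), so this ring has to come from a 6Z olefin, whereas the C2–C3 oxirane (2R,3R) is the trans, geraniol-type one.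

## Route

Step 1
Reactants: 1 geraniol
Product: 2 (2R,3R)-2,3-epoxygeraniol
Conditions: Ti(OiPr)4 (cat.), D-(−)-diisopropyl tartrate (cat.), t-BuOOH, 4 Å MS, CH2Cl2, −20 °C
Reagents that add atoms: tert-butyl hydroperoxide, CC(C)(C)OO
Why: The Katsuki–Sharpless asymmetric epoxidation is hydroxyl-directed, so only the allylic C2=C3 olefin reacts, and the D-(−)-tartrate catalyst delivers oxygen to the face that gives the (2R,3R)-oxirane (the antipode of the L-(+)-tartrate product), with the E geometry fixing C1 and C4 trans.

Step 2
Reactants: 2 (2R,3R)-2,3-epoxygeraniol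
Product: 3 (2R,3R)-2,3-epoxygeranyl tert-butyldimethylsilyl ether
Conditions: TBSCl, imidazole, CH2Cl2, 0 °C to rt
Reagents that add atoms: tert-butyldimethylsilyl chloride, C[Si](C)(Cl)C(C)(C)C
Why: Standard silylation of a primary alcohol under non-acidic conditions leaves the oxirane intact and removes the only acidic proton before the organometallic steps.

Step 3
Reactants: 3 (2R,3R)-2,3-epoxygeranyl tert-butyldimethylsilyl ether
Product: 5 (4R,5R)-6-(tert-butyldimethylsilyloxy)-4,5-epoxy-4-methylhexanal, via secondary ozonide 4 (not isolated)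
Conditions: O3, CH2Cl2, −78 °C; then Me2S, −78 °C to rt
Reagents that add atoms: ozone, [O-][O+]=O
Why: Ozonolysis with reductive work-up cleaves the only C=C left, the oxirane and silyl ether are inert to ozone at −78 °C, and no stereocentre is touched.

Step 4
Reactants: 5 (4R,5R)-6-(tert-butyldimethylsilyloxy)-4,5-epoxy-4-methylhexanal
Product: 6 (2R,3R,6Z)-1-(tert-butyldimethylsilyloxy)-2,3-epoxy-7-iodo-3-methyloct-6-ene
Conditions: EtPPh3I, n-BuLi, THF; I2, −78 °C; NaHMDS, −20 °C; then 5, −78 to −20 °C
Reagents that add atoms: ethyltriphenylphosphonium iodide, CC[P+](c1ccccc1)(c1ccccc1)c1ccccc1.[I-]; iodine, II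
Why: The Stork–Zhao-type Wittig olefination with the non-stabilised α-iodoethylidene ylide runs under kinetic control through the cis-oxaphosphetane and should give the (Z)-2-iodoalkene with iodine cis to C5, which is the handle needed for a Z-trisubstituted olefin.

Step 5
Reactants: 6 (2R,3R,6Z)-1-(tert-butyldimethylsilyloxy)-2,3-epoxy-7-iodo-3-methyloct-6-ene
Product: 7 (2R,3R,6Z)-1-(tert-butyldimethylsilyloxy)-2,3-epoxy-3,7-dimethylundeca-6,10-diene
Conditions: 3-butenylzinc bromide, PdCl2(dppf) (cat.), THF, rt
Reagents that add atoms: 3-butenylzinc bromide, C=CCC[Zn]Br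
Why: Negishi coupling of a homoallylzinc reagent with an alkenyl iodide proceeds with retention at the sp2 carbon, so C8 ends up cis to C5 (6Z), and the organozinc does not attack the oxirane or the silyl ether.

Step 6
Reactants: 7 (2R,3R,6Z)-1-(tert-butyldimethylsilyloxy)-2,3-epoxy-3,7-dimethylundeca-6,10-diene
Product: 8 (2R,3R,6R,7S)-1-(tert-butyldimethylsilyloxy)-2,3:6,7-diepoxy-3,7-dimethylundec-10-ene
Conditions: D-fructose-derived Shi ketone (cat.), Oxone, K2CO3, Bu4NHSO4 (cat.), Na2B4O7/Na2EDTA buffer, MeCN–dimethoxymethane–H2O, 0 °C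
Reagents that add atoms: Oxone (active salt potassium peroxymonosulfate), [K+].[O-]S(=O)(=O)OO
Why: In the Shi epoxidation the electrophilic chiral dioxirane prefers the trisubstituted C6=C7 over the monosubstituted C10=C11, and the spiro transition state places the single vinylic H (on C6) in the hindered quadrant, so the D-fructose ketone attacks the same C6 face as in E-olefins that give (R,R)-oxiranes, which sets 6R and, by syn addition to the Z olefin, 7S with C5 and C8 cis.

Step 7
Reactants: 8 (2R,3R,6R,7S)-1-(tert-butyldimethylsilyloxy)-2,3:6,7-diepoxy-3,7-dimethylundec-10-ene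
Product: 9 (2R,3R,6R,7S,10Z)-1-(tert-butyldimethylsilyloxy)-2,3:6,7-diepoxy-3,7-dimethyl-11-(4,4,5,5-tetramethyl-1,3,2-dioxaborolan-2-yl)dodec-10-ene (Bpin trans to C9; Z only because C outranks B)
Conditions: isopropenylboronic acid pinacol ester, Hoveyda–Grubbs II (cat.), CH2Cl2, 40 °C
Reagents that add atoms: isopropenylboronic acid pinacol ester, C=C(C)B1OC(C)(C)C(C)(C)O1
Why: Olefin cross metathesis of a fast-reacting terminal alkene with a 1,1-disubstituted alkenyl boronate that barely homodimerises is a known route to trisubstituted alkenyl boronates, its reversibility favours the isomer with the bulky Bpin trans to the chain, and oxiranes and silyl ethers tolerate the Ru carbene.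

Step 8
Reactants: 10 3-bromobut-3-en-1-ol
Product: 11 3-bromobut-3-en-1-yl 2,4,6-triisopropylbenzoate
Conditions: 2,4,6-triisopropylbenzoic acid, PPh3, DIAD, THF, 0 °C to rt
Reagents that add atoms: 2,4,6-triisopropylbenzoic acid, CC(C)c1cc(C(C)C)c(C(=O)O)c(C(C)C)c1
Why: The Mitsunobu esterification suits this very hindered acid because the C–O bond forms by SN2 attack of the carboxylate on the activated primary carbon and not by attack at the shielded acyl carbon.

Step 9
Reactants: 11 3-bromobut-3-en-1-yl 2,4,6-triisopropylbenzoate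
Product: 12 4-methyl-3-methylidenepentyl 2,4,6-triisopropylbenzoate
Conditions: i-PrZnBr, PdCl2(dppf) (cat.), THF, rt to 40 °C
Reagents that add atoms: isopropylzinc bromide, CC(C)[Zn]Br
Why: In this Negishi coupling of a secondary alkylzinc with a 2-bromoalkene, the wide-bite-angle dppf ligand speeds reductive elimination over β-hydride elimination, so isopropyl is transferred unrearranged while the shielded ester stays inert.

Step 10
Reactants: 12 4-methyl-3-methylidenepentyl 2,4,6-triisopropylbenzoate; 9 alkenyl pinacol boronate (C1–C11)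
Product: 16 (2R,3R,6R,7S,10E,12R)-1-(tert-butyldimethylsilyloxy)-2,3:6,7-diepoxy-3,7,11,15-tetramethyl-14-methylidenehexadec-10-en-12-ol, via lithiated benzoate 13 (not isolated), via boronate complex 14 (not isolated), via allylic boronic ester 15 (not isolated)
Conditions: 12, s-BuLi, (−)-sparteine, Et2O, −78 °C; then 9, −78 °C, then warm to 35 °C; then NaOH, H2O2, THF–H2O, 0 °C
Reagents that add atoms: hydrogen peroxide, OO
Why: s-BuLi/(−)-sparteine removes the pro-S hydrogen at C12 of 12 under direction by the benzoate carbonyl and gives the configurationally stable (S)-organolithium 13, which adds with retention to the empty orbital on boron of 9, so that in complex 14 two carbons of like (nucleophilic) polarity, sp2 C11 and sp3 C12, sit on one boron atom. On warming, C11 migrates from boron to C12 anti to the departing triisopropylbenzoate (1,2-metallate rearrangement, inversion at C12, olefin geometry at C11 retained), and NaOH/H2O2 then replaces the temporary C12–B bond of 15 by C12–O with retention. The closest known reaction type is lithiation–borylation, the reagent-controlled form of the Matteson homologation, of primary carbamates and hindered benzoates with alkenyl pinacol boronic esters, which gives α-chiral allylic boronic esters and, after oxidation, allylic alcohols. No ring is closed, and the only new stereocentre, C12, is set as R by the s-BuLi/(−)-sparteine pair through the stereospecific retention–inversion–retention sequence, independently of the four remote oxirane centres. The step needs boron to win over the oxiranes and the silyl ether as the site of attack, which is secured by the very fast capture of organolithiums by Bpin at −78 °C, by both oxiranes being trisubstituted and by a leaving group good enough that no Lewis acid additive is needed, and it needs C12–H to win over the allylic C13–H, which is secured by complex-induced proximity to the ester carbonyl. Because C12 enters as a carbanion at the alcohol oxidation level, the β,γ-unsaturated aldehyde 4-methyl-3-methylidenepentanal, which would slip into conjugation, is never needed.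

Step 11
Reactants: 16 C1 silyl ether of the target
Product: 17 (2R,3R,6R,7S,10E,12R)-2,3:6,7-diepoxy-3,7,11,15-tetramethyl-14-methylidenehexadec-10-ene-1,12-diol (target)
Conditions: TBAF, AcOH, THF, 0 °C
Reagents that add atoms: none
Why: Fluoride-mediated desilylation cleaves only the Si–O bond, and the acetic acid buffer keeps the freed C1 alkoxide from starting a Payne rearrangement of the C2–C3 oxirane, so no stereocentre is touched.

## Compound list

1 | geraniol, (2E)-3,7-dimethylocta-2,6-dien-1-ol | CC(C)=CCC/C(C)=C/CO | starting material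
2 | (2R,3R)-2,3-epoxygeraniol | CC(C)=CCC[C@@]1(C)O[C@@H]1CO | intermediate
3 | (2R,3R)-2,3-epoxygeranyl TBS ether | CC(C)=CCC[C@@]1(C)O[C@@H]1CO[Si](C)(C)C(C)(C)C | intermediate
4 | secondary ozonide of 3 (3,3-dimethyl-1,2,4-trioxolane bearing the C1–C5 chain; acetal carbon unassigned) | CC1(C)OOC(CC[C@@]2(C)O[C@@H]2CO[Si](C)(C)C(C)(C)C)O1 | intermediate
5 | (4R,5R)-6-(TBS-oxy)-4,5-epoxy-4-methylhexanal | O=CCC[C@@]1(C)O[C@@H]1CO[Si](C)(C)C(C)(C)C | intermediate
6 | (2R,3R,6Z)-1-(TBS-oxy)-2,3-epoxy-7-iodo-3-methyloct-6-ene | C/C(I)=C/CC[C@@]1(C)O[C@@H]1CO[Si](C)(C)C(C)(C)C | intermediate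
7 | (2R,3R,6Z)-1-(TBS-oxy)-2,3-epoxy-3,7-dimethylundeca-6,10-diene | C=CCC/C(C)=C\CC[C@@]1(C)O[C@@H]1CO[Si](C)(C)C(C)(C)C | intermediate
8 | (2R,3R,6R,7S)-1-(TBS-oxy)-2,3:6,7-diepoxy-3,7-dimethylundec-10-ene | C=CCC[C@]1(C)O[C@@H]1CC[C@@]1(C)O[C@@H]1CO[Si](C)(C)C(C)(C)C | intermediate
9 | C1–C11 alkenyl pinacol boronate, Bpin and CH3 on C11, Bpin trans to C9 | CC1(C)OB(OC1(C)C)/C(C)=C/CC[C@]1(C)O[C@@H]1CC[C@@]1(C)O[C@@H]1CO[Si](C)(C)C(C)(C)C | intermediate
10 | 3-bromobut-3-en-1-ol | C=C(Br)CCO | starting material
11 | 3-bromobut-3-en-1-yl 2,4,6-triisopropylbenzoate | C=C(Br)CCOC(=O)c1c(C(C)C)cc(C(C)C)cc1C(C)C | intermediate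
12 | 4-methyl-3-methylidenepentyl 2,4,6-triisopropylbenzoate | C=C(CCOC(=O)c1c(C(C)C)cc(C(C)C)cc1C(C)C)C(C)C | intermediate
13 | (S)-1-lithio-4-methyl-3-methylidenepentyl 2,4,6-triisopropylbenzoate (sparteine complex) | C=C(C[C@H]([Li])OC(=O)c1c(C(C)C)cc(C(C)C)cc1C(C)C)C(C)C | intermediate
14 | lithium boronate complex, with C11 and (S)-C12 both on boron | [Li+].C=C(C[C@H]([B-]1(OC(C)(C)C(C)(C)O1)/C(C)=C/CC[C@]1(C)O[C@@H]1CC[C@@]1(C)O[C@@H]1CO[Si](C)(C)C(C)(C)C)OC(=O)c1c(C(C)C)cc(C(C)C)cc1C(C)C)C(C)C | intermediate
15 | (12R,10E)-allylic pinacol boronic ester (Bpin on C12) | C=C(C[C@@H](B1OC(C)(C)C(C)(C)O1)/C(C)=C/CC[C@]1(C)O[C@@H]1CC[C@@]1(C)O[C@@H]1CO[Si](C)(C)C(C)(C)C)C(C)C | intermediate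
16 | C1 TBS ether of the target | C=C(C[C@@H](O)/C(C)=C/CC[C@]1(C)O[C@@H]1CC[C@@]1(C)O[C@@H]1CO[Si](C)(C)C(C)(C)C)C(C)C | intermediate
17 | (2R,3R,6R,7S,10E,12R)-2,3:6,7-diepoxy-3,7,11,15-tetramethyl-14-methylidenehexadec-10-ene-1,12-diol | C=C(C[C@@H](O)/C(C)=C/CC[C@]1(C)O[C@@H]1CC[C@@]1(C)O[C@@H]1CO)C(C)C | target

## Step count

Total step count: 11. Longest linear sequence: 9 steps (steps 1–7, 10, 11).

## Steps most likely to fail

**Step 10.**
- Risk: lithiation of 12 may be incomplete or misdirected to the allylic C13–H, the organolithium may be lost to oxirane opening, or the 1,2-shift of the α-branched alkenyl group may be too slow, letting the boronate complex fall apart.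
- Fallback: it sets out from 9 and comes back at 15. Vinyllithium is added to 9 at low temperature to give the lithium bis(alkenyl)borate F1. Separately, 3-methylbutan-2-one is converted through its kinetic enolate (LDA, then PhNTf2) into 3-methylbut-1-en-2-yl trifluoromethanesulfonate F2.
- A Pd(OAc)2/MandyPhos-catalysed enantioselective conjunctive cross-coupling of the two follows. The alkenyl–Pd(II) species binds the unsubstituted vinyl group, C11 migrates from boron to C12, and reductive elimination forms C13–C14.
- This should give 15, which is oxidised as in step 10. Here C12 is set by the ligand antipode (both are sold), and no strong base touches the right-hand part.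

**Step 6.**
- Risk: facial selectivity may be poor, because in the Z olefin the larger C8 methylene occupies the quadrant that holds only a methyl group in E olefins. The resulting diastereomers differ at remote centres and may be hard to separate.
- Fallback: it sets out from 5 and comes back at 8, so it also bypasses steps 4 and 5.
- Still–Gennari olefination of 5 with methyl 2-[bis(2,2,2-trifluoroethoxy)phosphoryl]propanoate (KHMDS, 18-crown-6) gives the (Z)-enoate F3.
- DIBAL-H at −78 °C gives the (Z)-allylic alcohol F4.
- Katsuki–Sharpless epoxidation with L-(+)-diethyl tartrate, now directed by the C8 hydroxyl, gives the (6R,7S)-epoxy alcohol F5.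
- Tf2O/2,6-lutidine gives the primary triflate F6. Copper-catalysed displacement with allylmagnesium bromide at low temperature then installs C9–C11 and gives 8.

**Step 7.**
- Risk: the metathesis may stall at the hindered trisubstituted olefin, 8 may homodimerise, or geometric control may erode.
- Fallback: it sets out from 8 and comes back at 9. Lemieux–Johnson cleavage (OsO4 cat., NaIO4, 2,6-lutidine, dioxane–H2O) of the terminal alkene gives the C10 aldehyde F7.
- A boron–Wittig olefination of this aldehyde with lithiated 1,1-bis(pinacolboryl)ethane (LiTMP, THF, −78 °C) should give 9 with Bpin trans to the chain.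

## Further compounds

F1 | step 10 | lithium bis(alkenyl)borate from 9 and vinyllithium | [Li+].C=C[B-]1(OC(C)(C)C(C)(C)O1)/C(C)=C/CC[C@]1(C)O[C@@H]1CC[C@@]1(C)O[C@@H]1CO[Si](C)(C)C(C)(C)C
F2 | step 10 | 3-methylbut-1-en-2-yl trifluoromethanesulfonate | C=C(OS(=O)(=O)C(F)(F)F)C(C)C
F3 | step 6 | methyl (2Z,6R,7R)-8-(TBS-oxy)-6,7-epoxy-2,6-dimethyloct-2-enoate | COC(=O)/C(C)=C\CC[C@@]1(C)O[C@@H]1CO[Si](C)(C)C(C)(C)C
F4 | step 6 | (2Z,6R,7R)-8-(TBS-oxy)-6,7-epoxy-2,6-dimethyloct-2-en-1-ol | OC/C(C)=C\CC[C@@]1(C)O[C@@H]1CO[Si](C)(C)C(C)(C)C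
F5 | step 6 | bis-oxirane alcohol with C8–OH, (6R,7S) and (2R,3R) in target numbering | OC[C@]1(C)O[C@@H]1CC[C@@]1(C)O[C@@H]1CO[Si](C)(C)C(C)(C)C
F6 | step 6 | C8 trifluoromethanesulfonate of F5 | O=S(=O)(OC[C@]1(C)O[C@@H]1CC[C@@]1(C)O[C@@H]1CO[Si](C)(C)C(C)(C)C)C(F)(F)F
F7 | step 7 | C10 aldehyde, (2R,3R,6R,7S)-bis-oxirane with C1–O-TBS | O=CCC[C@]1(C)O[C@@H]1CC[C@@]1(C)O[C@@H]1CO[Si](C)(C)C(C)(C)C
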